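**Plan**

- Numbering used: quinone C1 (C=O between C2–OMe and C6), C3–H, C4 (C=O), C5–H; side chain C1'H2–C2'H(OAc)–C13H27 on C6; C2' is (R).
- Retrosynthesis: remove the acetyl group; re-join the C2' oxygen to C1, giving a 7-methoxy-2-tridecyl-2,3-dihydrobenzofuran-5-ol (hydroquinone level, side-chain oxygen as a temporary ring ether); cut this arene at C4–C3 (the ring closure), C4–C5 and C1–C6.
- Enabling feature: C4 is a lone carbonyl carbon between two ring CH groups (C3, C5) and para to the C1 oxygen, so it can come from a CO ligand. The C2' oxygen lies four bonds from C1 (O–C2'–C1'–C6–C1), so it can be the alkoxy group of a Fischer carbene at C1 and a two-atom tether to the alkyne C6≡C5.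
- Forward: (R)-epichlorohydrin → (R)-heptadec-1-yn-4-ol; separately methyl vinyl ether + Cr(CO)6 → (1-methoxyvinyl)acyl chromate; the alcohol is hung on the carbene carbon. One thermal step then forms the dihydrofuran ring (C1–C6) and the benzene ring (C4–C5, then C4–C3); CAN reopens the dihydrofuran to the quinone; acetylation ends the route.
- Stereochemistry: the single stereocentre comes from (R)-epichlorohydrin; its C–O bond is never broken (O–H exchange at the carbene carbon, aryl–O cleavage in the oxidation).

Key step: step 5

Assumption: (R)-epichlorohydrin, dodecylmagnesium bromide, lithium acetylide–ethylenediamine complex, methyl vinyl ether and hexacarbonylchromium are bought.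

**Route**

Step 1
Reactants: 1 (R)-epichlorohydrin; 2 dodecylmagnesium bromide
Product: 3 (2R)-1-chloropentadecan-2-ol
Conditions: CuI (10 mol %), THF, −40 → 0 °C; then 1 M HCl
Reagents that add atoms: none
Why: Copper-catalysed Grignard opening of the epoxide at its unsubstituted carbon (SN2) should outrun chloride displacement, so the stereocentre of 1 is carried over untouched as the (R)-chlorohydrin.

Step 2
Reactants: 3 (2R)-1-chloropentadecan-2-ol
Product: 5 (4R)-heptadec-1-yn-4-ol, via epoxide 4 (not isolated)
Conditions: LiC≡CH·H2NCH2CH2NH2 (3 equiv), DMSO, 0 °C → rt; then H2O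
Reagents that add atoms: lithium acetylide–ethylenediamine complex, [Li+].[C-]#C.NCCN
Why: The lithium alkoxide should close to the terminal epoxide (intramolecular Williamson reaction) and a second acetylide should open it at CH2 (SN2 epoxide alkynylation), so the carbinol carbon is never a reaction centre and stays (R).

Step 3
Reactants: 6 methyl vinyl ether; 7 hexacarbonylchromium
Product: 10 tetramethylammonium pentacarbonyl(2-methoxyacryloyl)chromate, via 1-methoxyvinyllithium 8 (not isolated), via lithium acylate 9 (not isolated)
Conditions: t-BuLi, THF, −78 → 0 °C; Cr(CO)6, Et2O/THF, 0 °C → rt; then Me4NBr, degassed H2O, 0 °C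
Reagents that add atoms: tetramethylammonium bromide, C[N+](C)(C)C.[Br-]
Why: Fischer acyl-metalate synthesis: α-lithiation of the enol ether, addition of the vinyllithium to a CO ligand, then cation exchange to the storable tetramethylammonium salt; no stereocentre is involved.

Step 4
Reactants: 10 tetramethylammonium pentacarbonyl(2-methoxyacryloyl)chromate; 5 (4R)-heptadec-1-yn-4-ol
Product: 12 pentacarbonyl{[(4R)-heptadec-1-yn-4-yloxy](1-methoxyethenyl)methylidene}chromium, via acetoxycarbene complex 11 (not isolated)
Conditions: AcBr (0.95 equiv), CH2Cl2, −40 °C; then 5, −40 → −10 °C; cold filtration through SiO2, kept ≤ 0 °C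
Reagents that add atoms: none
Why: O-acylation of the acylate should give a highly electrophilic acyloxycarbene that undergoes addition–elimination at the carbene carbon with the secondary alcohol (acyloxy/alkoxy exchange, the standard entry to isopropoxy- and menthyloxy-carbene complexes); only the O–H bond of 5 is broken, so the carbinol carbon stays (R), and the product is kept cold because CO loss would start step 5.

Step 5
Reactants: 12 pentacarbonyl{[(4R)-heptadec-1-yn-4-yloxy](1-methoxyethenyl)methylidene}chromium
Product: 14 2-[(2R)-2-hydroxypentadecyl]-6-methoxy-1,4-benzoquinone, via dihydrobenzofuranol 13 (not isolated)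
Conditions: THF (0.01 M), 55 °C, Ar; then CAN (7 equiv), MeCN/H2O, 0 °C
Reagents that add atoms: water, O
Why: Dötz benzannulation run intramolecularly through an alkynyloxy tether (closest type: benzannulation of alkoxy(alkenyl)carbene chromium complexes with alkynes, including the variant with the alkyne hung on the carbene oxygen): thermal CO loss, 5-exo-dig insertion of the tethered alkyne into Cr=C (C1–C6 bond, closing the dihydrofuran ring), CO insertion at the new carbene carbon C5 to give the chromium-bound dienylketene, then 6π-electrocyclisation of the ketene carbon C4 onto the vinyl CH2 (C3) closes the carbocycle, and tautomerisation gives phenol 13 as its labile Cr(CO)3 complex. The step needs regiocontrol opposite to the intermolecular preference (a free terminal alkyne would place its substituent next to the CO-derived carbon and lead to the 2,5-isomer); the two-atom O–CH–CH2 tether allows only the internal alkyne carbon to bond to the carbene carbon, and the five-membered ring holds the ketene and the methoxyvinyl group cis on C6=C1, as the electrocyclisation requires. Phenol formation over CO-free cyclopentannulation should be favoured by the alkenyl(alkoxy)carbene, the unsubstituted vinyl terminus and THF. No new stereocentre is formed and the C–O bond of the carbinol carbon is untouched. CAN then strips chromium and oxidises the p-alkoxyphenol; water adds at C7a and the hemiketal collapses with aryl–O cleavage, so the tether opens to the quinone and the free (R)-alcohol with retention.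

Step 6
Reactants: 14 2-[(2R)-2-hydroxypentadecyl]-6-methoxy-1,4-benzoquinone
Product: 15 target
Conditions: Ac2O, pyridine, CH2Cl2, 0 °C → rt
Reagents that add atoms: acetic anhydride, CC(=O)OC(C)=O
Why: Base-mediated O-acetylation of the secondary alcohol (acyl transfer, retention at carbon) should give the target; acid catalysts are avoided to exclude Thiele–Winter acetoxylation of the quinone.

**Compound list**

1 | (R)-epichlorohydrin | ClC[C@H]1CO1 | starting material
2 | dodecylmagnesium bromide | CCCCCCCCCCCC[Mg]Br | starting material
3 | (2R)-1-chloropentadecan-2-ol | CCCCCCCCCCCCC[C@@H](O)CCl | intermediate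
4 | (2R)-2-tridecyloxirane | CCCCCCCCCCCCC[C@@H]1CO1 | intermediate
5 | (4R)-heptadec-1-yn-4-ol | CCCCCCCCCCCCC[C@@H](O)CC#C | intermediate
6 | methyl vinyl ether | COC=C | starting material
7 | hexacarbonylchromium | O=C=[Cr](=C=O)(=C=O)(=C=O)(=C=O)=C=O | starting material
8 | 1-methoxyvinyllithium | [Li]C(=C)OC | intermediate
9 | lithium pentacarbonyl(2-methoxyacryloyl)chromate | [Li+].COC(=C)C([O-])=[Cr](=C=O)(=C=O)(=C=O)(=C=O)=C=O | intermediate
10 | tetramethylammonium pentacarbonyl(2-methoxyacryloyl)chromate | C[N+](C)(C)C.COC(=C)C([O-])=[Cr](=C=O)(=C=O)(=C=O)(=C=O)=C=O | intermediate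
11 | pentacarbonyl[(acetyloxy)(1-methoxyethenyl)methylidene]chromium | COC(=C)C(OC(C)=O)=[Cr](=C=O)(=C=O)(=C=O)(=C=O)=C=O | intermediate
12 | pentacarbonyl{[(4R)-heptadec-1-yn-4-yloxy](1-methoxyethenyl)methylidene}chromium | COC(=C)C(O[C@@H](CC#C)CCCCCCCCCCCCC)=[Cr](=C=O)(=C=O)(=C=O)(=C=O)=C=O | intermediate
13 | (2R)-7-methoxy-2-tridecyl-2,3-dihydro-1-benzofuran-5-ol | CCCCCCCCCCCCC[C@@H]1Cc2cc(O)cc(OC)c2O1 | intermediate
14 | 2-[(2R)-2-hydroxypentadecyl]-6-methoxy-1,4-benzoquinone | CCCCCCCCCCCCC[C@@H](O)CC1=CC(=O)C=C(OC)C1=O | intermediate
15 | [(2R)-1-(5-methoxy-3,6-dioxocyclohexa-1,4-dien-1-yl)pentadecan-2-yl] acetate | CCCCCCCCCCCCC[C@H](CC1=CC(=O)C=C(OC)C1=O)OC(C)=O | target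

**Count and risks**

Total step count: 6. Longest linear sequence: 5 steps (steps 1, 2, 4, 5, 6); step 3 is the second branch.

Steps most likely to fail:

1. Step 5. The tethered alkyne may react intermolecularly (oligomerisation), the vinylcarbene may close without CO insertion (cyclopentannulation or furan formation), or the oxidative opening of the dihydrofuran may stall at the hemiketal. Fallback, from 3 back to 14, with the ring bought as an arene: 3 is closed with NaOH to epoxide 4, here isolated. Guaiacol is protected (MOMCl, i-Pr2NEt) as 1-methoxy-2-(methoxymethoxy)benzene F1. Lithiation ortho to the OMOM group (n-BuLi, TMEDA, Et2O, 0 °C) gives 3-methoxy-2-(methoxymethoxy)phenyllithium F2. F2 opens 4 at CH2 (BF3·OEt2, THF, −78 °C) to give (2R)-1-[3-methoxy-2-(methoxymethoxy)phenyl]pentadecan-2-ol F3. HCl/MeOH gives 2-[(2R)-2-hydroxypentadecyl]-6-methoxyphenol F4. Teuber oxidation (Fremy's salt, phosphate buffer, acetone/H2O) at the free para position should give 14.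

2. Step 4. The acetoxycarbene may decompose before exchange, or the hindered secondary alcohol may add to the vinyl terminus instead of exchanging at the carbene carbon. Fallback, from 3 back to 14, through a resorcinol-type arene: 3 is closed with NaOH to isolated 4. 1-Bromo-3,5-dimethoxybenzene and Mg give 3,5-dimethoxyphenylmagnesium bromide F5. F5 opens 4 (CuI cat., THF, −30 → 0 °C) to give (2R)-1-(3,5-dimethoxyphenyl)pentadecan-2-ol F6. NaSEt (DMF, 140 °C) removes one methyl group to give 3-[(2R)-2-hydroxypentadecyl]-5-methoxyphenol F7. Teuber oxidation para to the hydroxyl (between OMe and the side chain) should give 14.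

3. Step 6. Attack of the base on the methoxyquinone (addition, redox darkening) may outpace acylation of the hindered secondary alcohol. Fallback, from 14 back to 15, acylating at the hydroquinone level: reductive acetylation (Zn dust, Ac2O, NaOAc) gives (2R)-1-(2,5-diacetoxy-3-methoxyphenyl)pentadecan-2-yl acetate F8. Pyrrolidine (CH2Cl2, 0 °C) should cleave only the two aryl acetates, giving (2R)-1-(2,5-dihydroxy-3-methoxyphenyl)pentadecan-2-yl acetate F9. Ag2O (Et2O, rt) re-oxidises F9 to 15.

Further compounds
F1 | step 5 | 1-methoxy-2-(methoxymethoxy)benzene | COCOc1ccccc1OC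
F2 | step 5 | 3-methoxy-2-(methoxymethoxy)phenyllithium | [Li]c1cccc(OC)c1OCOC
F3 | step 5 | (2R)-1-[3-methoxy-2-(methoxymethoxy)phenyl]pentadecan-2-ol | CCCCCCCCCCCCC[C@@H](O)Cc1cccc(OC)c1OCOC
F4 | step 5 | 2-[(2R)-2-hydroxypentadecyl]-6-methoxyphenol | CCCCCCCCCCCCC[C@@H](O)Cc1cccc(OC)c1O
F5 | step 4 | 3,5-dimethoxyphenylmagnesium bromide | COc1cc(OC)cc([Mg]Br)c1
F6 | step 4 | (2R)-1-(3,5-dimethoxyphenyl)pentadecan-2-ol | CCCCCCCCCCCCC[C@@H](O)Cc1cc(OC)cc(OC)c1
F7 | step 4 | 3-[(2R)-2-hydroxypentadecyl]-5-methoxyphenol | CCCCCCCCCCCCC[C@@H](O)Cc1cc(O)cc(OC)c1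
F8 | step 6 | (2R)-1-(2,5-diacetoxy-3-methoxyphenyl)pentadecan-2-yl acetate | CCCCCCCCCCCCC[C@@H](OC(C)=O)Cc1cc(OC(C)=O)cc(OC)c1OC(C)=O
F9 | step 6 | (2R)-1-(2,5-dihydroxy-3-methoxyphenyl)pentadecan-2-yl acetate | CCCCCCCCCCCCC[C@@H](OC(C)=O)Cc1cc(O)cc(OC)c1O
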